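**Retrosynthetic overview**
- The last step is acidolytic removal of a tert-butyl ester and a triethylsilyl (TES) ether; before that, the ring C3–acyl bond is cut (O-acylation, then O→C acyl shift of a C12 acid onto the preformed (R)-6-methylpyran-2,4-dione).
- The (E)-alkene is cut by cross-metathesis into vinyl ester fragment A and (R)-4-methylhept-6-enoic acid fragment B.
- Fragment A: an anti-2-vinyl-1,3-diol from CuI/vinyl Grignard opening of a Sharpless epoxy alcohol; its sec-butyl centre, the first stereocentre of the route, comes from Ru–H8-BINAP hydrogenation of tiglic acid.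
- Fragment B: geraniol → (R)-citronellol (Ru–BINAP hydrogenation) → methylenation → selective cleavage of the trisubstituted alkene.
- Ring order: the single ring (fragment C) is made on its own by ketoreductase reduction of ethyl acetoacetate, Claisen extension and acid lactonisation, and is attached intact.

Assumption: the acylpyranone is handled as the enol tautomer written in the target SMILES, and dione 28 is written in its diketo form.

**Fragment A**

Step 1
Reactants: 1 tiglic acid ((E)-2-methylbut-2-enoic acid)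
Product: 2 (S)-2-methylbutanoic acid
Conditions: H2 (2 atm), Ru(OAc)2[(S)-H8-BINAP] (0.5 mol %), MeOH, 20 °C
Reagents that add atoms: none
Why: Carboxylate-directed Ru–H8-BINAP asymmetric hydrogenation of the trisubstituted enoic acid gives the (S)-acid with the (S)-ligand (about 97% ee), which sets the sec-butyl stereocentre.

Step 2
Reactants: 2 (S)-2-methylbutanoic acid
Product: 3 (S)-2-methylbutan-1-ol
Conditions: LiAlH4, Et2O, 0 °C → reflux; H2O quench
Reagents that add atoms: none
Why: LiAlH4 reduction of the acid to the primary alcohol leaves the α-stereocentre untouched.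

Step 3
Reactants: 3 (S)-2-methylbutan-1-ol; 4 ethyl (triphenylphosphoranylidene)acetate
Product: 6 ethyl (S,E)-4-methylhex-2-enoate, via (S)-2-methylbutanal 5 (not isolated)
Conditions: TEMPO (10 mol %), PhI(OAc)2 (1.1 equiv), CH2Cl2, rt; then 4 (1.3 equiv), rt
Reagents that add atoms: none
Why: The non-basic TEMPO/PhI(OAc)2 oxidation spares the labile α-centre of the volatile aldehyde, and Wittig olefination with the stabilised ylide in the same flask gives the (E)-enoate (>20:1).

Step 4
Reactants: 6 ethyl (S,E)-4-methylhex-2-enoate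
Product: 7 (S,E)-4-methylhex-2-en-1-ol
Conditions: i-Bu2AlH (2.3 equiv), CH2Cl2, −78 °C; aq. KNaC4H4O6
Reagents that add atoms: none
Why: DIBAL-H 1,2-reduction of the enoate at low temperature gives the (E)-allylic alcohol without conjugate reduction.

Step 5
Reactants: 7 (S,E)-4-methylhex-2-en-1-ol
Product: 8 [(2R,3R)-3-[(2S)-butan-2-yl]oxiran-2-yl]methanol
Conditions: Ti(OiPr)4 (5 mol %), D-(−)-diethyl tartrate (6 mol %), t-BuOOH (2 equiv), 4 Å molecular sieves, CH2Cl2, −20 °C
Reagents that add atoms: tert-butyl hydroperoxide, CC(C)(C)OO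
Why: Katsuki–Sharpless asymmetric epoxidation is reagent-controlled for primary (E)-allylic alcohols, and D-(−)-DET gives the (2R,3R)-epoxide (the mirror sense of the (2S,3S) products from L-(+)-DET), fixing the carbinol centre and preparing the neighbouring carbon for inversion.

Step 6
Reactants: 8 [(2R,3R)-3-[(2S)-butan-2-yl]oxiran-2-yl]methanol; 9 vinylmagnesium bromide
Product: 10 (2S,3R,4S)-2-ethenyl-4-methylhexane-1,3-diol
Conditions: 9 (4 equiv), CuI (20 mol %), THF/Et2O, −40 → −10 °C; aq. NH4Cl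
Reagents that add atoms: none
Why: Copper-catalysed Grignard opening of the 2,3-epoxy alcohol is an SN2 attack with inversion at C2, away from the branched sec-butyl group, so the trans-epoxide gives the anti-2-vinyl-1,3-diol, and any 1,2-diol regioisomer is removed by chromatography.

Step 7
Reactants: 10 (2S,3R,4S)-2-ethenyl-4-methylhexane-1,3-diol
Product: 11 (2S,3R,4S)-2-ethenyl-4-methyl-1,3-bis(triethylsilyloxy)hexane
Conditions: Et3SiOTf (2.4 equiv), 2,6-lutidine (4 equiv), CH2Cl2, −78 → 0 °C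
Reagents that add atoms: triethylsilyl trifluoromethanesulfonate, CC[Si](CC)(CC)OS(=O)(=O)C(F)(F)F
Why: Silyl triflate with a hindered pyridine base silylates both the primary and the hindered secondary hydroxyl (silyl ether protection).

Step 8
Reactants: 11 (2S,3R,4S)-2-ethenyl-4-methyl-1,3-bis(triethylsilyloxy)hexane
Product: 12 (2S,3R,4S)-2-ethenyl-4-methyl-3-(triethylsilyloxy)hexan-1-ol
Conditions: PPTS (0.2 equiv), MeOH/CH2Cl2 (1:4), −10 → 0 °C
Reagents that add atoms: none
Why: Acid-catalysed methanolysis cleaves the unhindered primary TES ether much faster than the flanked secondary one (selective desilylation).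

Step 9
Reactants: 12 (2S,3R,4S)-2-ethenyl-4-methyl-3-(triethylsilyloxy)hexan-1-ol
Product: 13 (2R,3R,4S)-2-ethenyl-4-methyl-3-(triethylsilyloxy)hexanal
Conditions: Dess–Martin periodinane (1.3 equiv), NaHCO3, CH2Cl2, 0 °C → rt; used crude at once
Reagents that add atoms: none
Why: Buffered Dess–Martin oxidation gives the α-vinyl aldehyde under near-neutral conditions that neither epimerise C2 nor move the double bond into conjugation.

Step 10
Reactants: 13 (2R,3R,4S)-2-ethenyl-4-methyl-3-(triethylsilyloxy)hexanal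
Product: 14 (2R,3R,4S)-2-ethenyl-4-methyl-3-(triethylsilyloxy)hexanoic acid
Conditions: NaClO2, NaH2PO4, 2-methyl-2-butene, t-BuOH/H2O, 0 °C → rt
Reagents that add atoms: sodium chlorite, [Na+].[O-]Cl=O
Why: Pinnick oxidation converts the aldehyde to the acid at about pH 4 while 2-methyl-2-butene scavenges HOCl, so the vinyl group and the α-centre are untouched.

Step 11
Reactants: 14 (2R,3R,4S)-2-ethenyl-4-methyl-3-(triethylsilyloxy)hexanoic acid
Product: 15 tert-butyl (2R,3R,4S)-2-ethenyl-4-methyl-3-(triethylsilyloxy)hexanoate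
Conditions: O-tert-butyl-N,N'-diisopropylisourea (3 equiv), CH2Cl2, rt, 24 h
Reagents that add atoms: O-tert-butyl-N,N'-diisopropylisourea, CC(C)NC(=NC(C)C)OC(C)(C)C
Why: The isourea alkylates the carboxylate oxygen (tert-butyl transfer) under neutral conditions, so the hindered acid is esterified without acyl activation and thus without epimerisation or alkene migration.

**Fragment B**

Step 12
Reactants: 16 geraniol
Product: 17 (R)-citronellol
Conditions: H2 (100 atm), Ru(OAc)2[(S)-BINAP] (0.2 mol %), 95% aq. MeOH, 20 °C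
Reagents that add atoms: none
Why: Noyori Ru–BINAP asymmetric hydrogenation reduces only the hydroxyl-directed allylic double bond, the (S)-ligand giving (R)-citronellol (96–98% ee) and leaving the remote trisubstituted alkene intact, which sets the chain methyl centre.

Step 13
Reactants: 17 (R)-citronellol
Product: 18 (R)-citronellal
Conditions: TEMPO (5 mol %), PhI(OAc)2 (1.1 equiv), CH2Cl2, rt
Reagents that add atoms: none
Why: TEMPO-catalysed alcohol oxidation stops at the aldehyde and avoids the acid-induced ene cyclisation of citronellal.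

Step 14
Reactants: 18 (R)-citronellal
Product: 19 (R)-4,8-dimethylnona-1,7-diene
Conditions: Ph3PCH3Br, KOtBu, THF, 0 °C → rt
Reagents that add atoms: methyltriphenylphosphonium bromide, C[P+](c1ccccc1)(c1ccccc1)c1ccccc1.[Br-]
Why: Wittig methylenation turns the aldehyde into the terminal vinyl group needed for metathesis, and the β-stereocentre cannot enolise.

Step 15
Reactants: 19 (R)-4,8-dimethylnona-1,7-diene
Product: 20 2,2-dimethyl-3-[(3R)-3-methylhex-5-en-1-yl]oxirane (mixture of oxirane epimers)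
Conditions: mCPBA (1.05 equiv), NaHCO3, CH2Cl2, 0 °C
Reagents that add atoms: 3-chloroperoxybenzoic acid, OOC(=O)c1cccc(Cl)c1
Why: Prilezhaev epoxidation with one equivalent of peracid is highly selective for the electron-rich trisubstituted alkene over the monosubstituted one.

Step 16
Reactants: 20 2,2-dimethyl-3-[(3R)-3-methylhex-5-en-1-yl]oxirane
Product: 21 (R)-4-methylhept-6-enal
Conditions: H5IO6 (1.2 equiv), THF/H2O, 0 °C → rt
Reagents that add atoms: none
Why: Periodic acid hydrolyses the epoxide to the glycol and cleaves it in the same pot (Malaprade cleavage) to the aldehyde and acetone, leaving the terminal alkene.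

Step 17
Reactants: 21 (R)-4-methylhept-6-enal
Product: 22 (R)-4-methylhept-6-enoic acid
Conditions: NaClO2, NaH2PO4, 2-methyl-2-butene, t-BuOH/H2O, 0 °C → rt
Reagents that add atoms: sodium chlorite, [Na+].[O-]Cl=O
Why: Pinnick oxidation gives the acid chemoselectively in the presence of the terminal alkene.

**Fragment C (the ring)**

Step 18
Reactants: 23 ethyl acetoacetate
Product: 24 ethyl (R)-3-hydroxybutanoate
Conditions: (R)-selective ketoreductase (NADPH-dependent alcohol dehydrogenase), NADP+ (cat.), i-PrOH (co-substrate), KH2PO4/K2HPO4 buffer pH 7, 30 °C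
Reagents that add atoms: none
Why: Ketoreductase-catalysed asymmetric reduction of the methyl ketone (anti-Prelog enzyme, hydride from isopropanol by cofactor recycling) gives the (R)-alcohol in >99% ee and sets the lactone stereocentre.

Step 19
Reactants: 24 ethyl (R)-3-hydroxybutanoate; 25 tert-butyl acetate
Product: 26 tert-butyl (R)-5-hydroxy-3-oxohexanoate
Conditions: 25 (4 equiv), LiN(iPr)2 (4 equiv), THF, −78 °C; then 24, −78 → −20 °C; aq. NH4Cl
Reagents that add atoms: none
Why: Crossed Claisen condensation with excess lithium enolate of tert-butyl acetate (the extra equivalents deprotonate the hydroxyl and the product) extends the ester to the δ-hydroxy-β-keto ester without touching the carbinol centre.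

Step 20
Reactants: 26 tert-butyl (R)-5-hydroxy-3-oxohexanoate
Product: 28 (R)-6-methyldihydro-2H-pyran-2,4(3H)-dione, via (R)-5-hydroxy-3-oxohexanoic acid 27 (not isolated)
Conditions: TFA/CH2Cl2 (1:4), 0 °C → rt
Reagents that add atoms: none
Why: TFA cleaves the tert-butyl ester and the δ-hydroxy-β-keto acid lactonises at once (acid-catalysed lactonisation) to the only ring of the target, with the stereocentre untouched.

**Union and end game**

Step 21
Reactants: 15 tert-butyl (2R,3R,4S)-2-ethenyl-4-methyl-3-(triethylsilyloxy)hexanoate; 22 (R)-4-methylhept-6-enoic acid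
Product: 29 (4R,6E,8R,9R,10S)-8-(tert-butoxycarbonyl)-4,10-dimethyl-9-(triethylsilyloxy)dodec-6-enoic acid
Conditions: second-generation Hoveyda–Grubbs catalyst RuCl2(H2IMes)(=CH-C6H4-2-OiPr) (5 mol %), 22 (3 equiv), CH2Cl2, 40 °C
Reagents that add atoms: none
Why: Olefin cross-metathesis between the allylically branched, slowly homodimerising vinyl ester and an excess of the unhindered alkenoic acid gives the cross product, with the bulk next to the new double bond favouring the (E)-isomer and the catalyst tolerating the free acid.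

Step 22
Reactants: 29 (4R,6E,8R,9R,10S)-8-(tert-butoxycarbonyl)-4,10-dimethyl-9-(triethylsilyloxy)dodec-6-enoic acid; 28 (R)-6-methyldihydro-2H-pyran-2,4(3H)-dione
Product: 31 tert-butyl (2R,3R,4S)-2-[(1E,4R)-7-[(6R)-4-hydroxy-6-methyl-2-oxo-5,6-dihydro-2H-pyran-3-yl]-4-methyl-7-oxohept-1-en-1-yl]-4-methyl-3-(triethylsilyloxy)hexanoate, via enol ester 30 (not isolated)
Conditions: DCC (1.2 equiv), DMAP (1.5 equiv), CH2Cl2, 0 °C → rt, 24 h
Reagents that add atoms: none
Why: Steglich-type O-acylation of the acidic cyclic 1,3-dione followed by DMAP-mediated O→C acyl migration (Fries-type rearrangement) gives the chelated 3-acyl-4-hydroxydihydropyranone, while the hindered silyl ether and the tert-butyl ester are inert.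

Step 23
Reactants: 31 tert-butyl (2R,3R,4S)-2-[(1E,4R)-7-[(6R)-4-hydroxy-6-methyl-2-oxo-5,6-dihydro-2H-pyran-3-yl]-4-methyl-7-oxohept-1-en-1-yl]-4-methyl-3-(triethylsilyloxy)hexanoate
Product: 32 (2R,3R,4S)-3-hydroxy-2-[(1E,4R)-7-[(6R)-4-hydroxy-6-methyl-2-oxo-5,6-dihydro-2H-pyran-3-yl]-4-methyl-7-oxohept-1-en-1-yl]-4-methylhexanoic acid (CNP0137396.1)
Conditions: TFA/CH2Cl2 (1:3), 0 °C → rt; aqueous work-up
Reagents that add atoms: none
Why: Acidolysis removes the tert-butyl ester (as isobutene) and the TES ether in one base-free operation, so the α-stereocentre, the β,γ-double bond and the acylpyranone are not disturbed.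

**Compound list**

1 | tiglic acid | C/C=C(\C)C(=O)O | starting material
2 | (S)-2-methylbutanoic acid | CC[C@H](C)C(=O)O | intermediate
3 | (S)-2-methylbutan-1-ol | CC[C@H](C)CO | intermediate
4 | ethyl (triphenylphosphoranylidene)acetate | CCOC(=O)C=P(c1ccccc1)(c1ccccc1)c1ccccc1 | starting material
5 | (S)-2-methylbutanal | CC[C@H](C)C=O | intermediate
6 | ethyl (S,E)-4-methylhex-2-enoate | CC[C@H](C)/C=C/C(=O)OCC | intermediate
7 | (S,E)-4-methylhex-2-en-1-ol | CC[C@H](C)/C=C/CO | intermediate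
8 | [(2R,3R)-3-[(2S)-butan-2-yl]oxiran-2-yl]methanol | CC[C@H](C)[C@H]1O[C@@H]1CO | intermediate
9 | vinylmagnesium bromide | C=C[Mg]Br | starting material
10 | (2S,3R,4S)-2-ethenyl-4-methylhexane-1,3-diol | CC[C@H](C)[C@@H](O)[C@@H](C=C)CO | intermediate
11 | (2S,3R,4S)-2-ethenyl-4-methyl-1,3-bis(triethylsilyloxy)hexane | CC[C@H](C)[C@@H](O[Si](CC)(CC)CC)[C@@H](C=C)CO[Si](CC)(CC)CC | intermediate
12 | (2S,3R,4S)-2-ethenyl-4-methyl-3-(triethylsilyloxy)hexan-1-ol | CC[C@H](C)[C@@H](O[Si](CC)(CC)CC)[C@@H](C=C)CO | intermediate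
13 | (2R,3R,4S)-2-ethenyl-4-methyl-3-(triethylsilyloxy)hexanal | CC[C@H](C)[C@@H](O[Si](CC)(CC)CC)[C@@H](C=C)C=O | intermediate
14 | (2R,3R,4S)-2-ethenyl-4-methyl-3-(triethylsilyloxy)hexanoic acid | CC[C@H](C)[C@@H](O[Si](CC)(CC)CC)[C@@H](C=C)C(=O)O | intermediate
15 | tert-butyl (2R,3R,4S)-2-ethenyl-4-methyl-3-(triethylsilyloxy)hexanoate | CC[C@H](C)[C@@H](O[Si](CC)(CC)CC)[C@@H](C=C)C(=O)OC(C)(C)C | intermediate
16 | geraniol | CC(C)=CCC/C(C)=C/CO | starting material
17 | (R)-citronellol | OCC[C@H](C)CCC=C(C)C | intermediate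
18 | (R)-citronellal | O=CC[C@H](C)CCC=C(C)C | intermediate
19 | (R)-4,8-dimethylnona-1,7-diene | C=CC[C@H](C)CCC=C(C)C | intermediate
20 | 2,2-dimethyl-3-[(3R)-3-methylhex-5-en-1-yl]oxirane (both oxirane epimers) | C=CC[C@H](C)CCC1OC1(C)C | intermediate
21 | (R)-4-methylhept-6-enal | C=CC[C@H](C)CCC=O | intermediate
22 | (R)-4-methylhept-6-enoic acid | C=CC[C@H](C)CCC(=O)O | intermediate
23 | ethyl acetoacetate | CCOC(=O)CC(C)=O | starting material
24 | ethyl (R)-3-hydroxybutanoate | C[C@@H](O)CC(=O)OCC | intermediate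
25 | tert-butyl acetate | CC(=O)OC(C)(C)C | starting material
26 | tert-butyl (R)-5-hydroxy-3-oxohexanoate | C[C@@H](O)CC(=O)CC(=O)OC(C)(C)C | intermediate
27 | (R)-5-hydroxy-3-oxohexanoic acid | C[C@@H](O)CC(=O)CC(=O)O | intermediate
28 | (R)-6-methyldihydro-2H-pyran-2,4(3H)-dione | C[C@@H]1CC(=O)CC(=O)O1 | intermediate
29 | (4R,6E,8R,9R,10S)-8-(tert-butoxycarbonyl)-4,10-dimethyl-9-(triethylsilyloxy)dodec-6-enoic acid | CC[C@H](C)[C@@H](O[Si](CC)(CC)CC)[C@@H](/C=C/C[C@H](C)CCC(=O)O)C(=O)OC(C)(C)C | intermediate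
30 | (6R)-6-methyl-2-oxo-5,6-dihydro-2H-pyran-4-yl (4R,6E,8R,9R,10S)-8-(tert-butoxycarbonyl)-4,10-dimethyl-9-(triethylsilyloxy)dodec-6-enoate | CC[C@H](C)[C@@H](O[Si](CC)(CC)CC)[C@@H](/C=C/C[C@H](C)CCC(=O)OC1=CC(=O)O[C@H](C)C1)C(=O)OC(C)(C)C | intermediate
31 | tert-butyl (2R,3R,4S)-2-[(1E,4R)-7-[(6R)-4-hydroxy-6-methyl-2-oxo-5,6-dihydro-2H-pyran-3-yl]-4-methyl-7-oxohept-1-en-1-yl]-4-methyl-3-(triethylsilyloxy)hexanoate | CC[C@H](C)[C@@H](O[Si](CC)(CC)CC)[C@@H](/C=C/C[C@H](C)CCC(=O)C1=C(O)C[C@@H](C)OC1=O)C(=O)OC(C)(C)C | intermediate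
32 | (2R,3R,4S)-3-hydroxy-2-[(1E,4R)-7-[(6R)-4-hydroxy-6-methyl-2-oxo-5,6-dihydro-2H-pyran-3-yl]-4-methyl-7-oxohept-1-en-1-yl]-4-methylhexanoic acid | CC[C@H](C)[C@@H](O)[C@@H](/C=C/C[C@H](C)CCC(=O)C1=C(O)C[C@@H](C)OC1=O)C(=O)O | target

**Step count and risks**

Total steps: 23. Longest linear sequence: 14 steps (steps 1–11, then 21–23).

The three steps most likely to fail:

Step 21 (cross-metathesis). The vinyl group of 15 sits on a crowded allylic carbon, so conversion may be low and some (Z)-isomer may form. The fallback makes the alkene by Julia–Kocienski olefination and sets out from 11 and 17. Ozonolysis of 11 (O3, CH2Cl2, −78 °C; PPh3) gives (2S,3R,4S)-4-methyl-3-(triethylsilyloxy)-2-[(triethylsilyloxy)methyl]hexanal F4. Mitsunobu reaction of 17 with 1-phenyl-1H-tetrazole-5-thiol (PPh3, DIAD) gives the citronellyl phenyltetrazolyl sulfide F5, which is oxidised ((NH4)6Mo7O24·4H2O cat., H2O2, EtOH) to the citronellyl phenyltetrazolyl sulfone F6. Deprotonation of F6 with KN(SiMe3)2 in DME at −60 °C and addition of F4 gives the (E)-alkene bis-TES diene F7. The operations of steps 8–11 are then repeated: PPTS/MeOH gives primary alcohol F8, Dess–Martin periodinane gives aldehyde F9, Pinnick oxidation gives acid F10, and the isourea gives tert-butyl ester F11. The operations of steps 15–17 follow on the trisubstituted alkene: mCPBA gives epoxide F12, H5IO6 gives the C12 aldehyde F13, and Pinnick oxidation gives 29, where the route is rejoined.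

Step 6 (epoxide opening). Attack at C3 or halohydrin formation would lower the yield of the 1,3-diol. The fallback uses a carboxylate-directed opening and sets out from 8. Oxidation with RuCl3 (cat.)/NaIO4 in CCl4/MeCN/H2O gives (2S,3R)-3-[(2S)-butan-2-yl]oxirane-2-carboxylic acid F1. (CH2=CH)2CuLi in THF/Et2O at −20 °C attacks C2 of the glycidic acid with inversion and gives (2R,3R,4S)-2-ethenyl-3-hydroxy-4-methylhexanoic acid F2. Et3SiOTf/2,6-lutidine silylates both oxygens to give triethylsilyl (2R,3R,4S)-2-ethenyl-4-methyl-3-(triethylsilyloxy)hexanoate F3, and K2CO3 in aqueous MeOH cleaves the labile silyl ester to give 14, where the route is rejoined (steps 7–10 are skipped).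

Step 22 (O-acylation and O→C acyl shift). The enol ester 30 may fail to rearrange or may be lost to hydrolysis. The fallback builds the ring after C-acylation of the open-chain keto ester and sets out from 26 and 29. Et3SiCl/imidazole converts 26 into tert-butyl (5R)-3-oxo-5-(triethylsilyloxy)hexanoate F14. 1-Chloro-N,N,2-trimethylprop-1-en-1-amine converts 29 into its acid chloride F15. Magnesium-mediated C-acylation of F14 (MgCl2, pyridine, CH2Cl2, 0 °C) with F15 gives the 2-acyl-3-oxo diester F16. TFA/CH2Cl2 then removes both TES ethers and both tert-butyl esters, and the freed δ-hydroxy tricarbonyl acid lactonises to give 32 directly, so this variant rejoins at 32 and replaces steps 22 and 23.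

**Further compounds**

F1 | step 6 | (2S,3R)-3-[(2S)-butan-2-yl]oxirane-2-carboxylic acid | CC[C@H](C)[C@H]1O[C@@H]1C(=O)O
F2 | step 6 | (2R,3R,4S)-2-ethenyl-3-hydroxy-4-methylhexanoic acid | CC[C@H](C)[C@@H](O)[C@@H](C=C)C(=O)O
F3 | step 6 | triethylsilyl (2R,3R,4S)-2-ethenyl-4-methyl-3-(triethylsilyloxy)hexanoate | CC[C@H](C)[C@@H](O[Si](CC)(CC)CC)[C@@H](C=C)C(=O)O[Si](CC)(CC)CC
F4 | step 21 | (2S,3R,4S)-4-methyl-3-(triethylsilyloxy)-2-[(triethylsilyloxy)methyl]hexanal | CC[C@H](C)[C@@H](O[Si](CC)(CC)CC)[C@@H](C=O)CO[Si](CC)(CC)CC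
F5 | step 21 | 5-{[(3R)-3,7-dimethyloct-6-en-1-yl]sulfanyl}-1-phenyl-1H-tetrazole | c1ccccc1-n1nnnc1SCC[C@H](C)CCC=C(C)C
F6 | step 21 | 5-{[(3R)-3,7-dimethyloct-6-en-1-yl]sulfonyl}-1-phenyl-1H-tetrazole | c1ccccc1-n1nnnc1S(=O)(=O)CC[C@H](C)CCC=C(C)C
F7 | step 21 | (2S,3R,4S)-2-[(1E,4R)-4,8-dimethylnona-1,7-dien-1-yl]-4-methyl-1,3-bis(triethylsilyloxy)hexane | CC[C@H](C)[C@@H](O[Si](CC)(CC)CC)[C@@H](/C=C/C[C@H](C)CCC=C(C)C)CO[Si](CC)(CC)CC
F8 | step 21 | (2S,3R,4S)-2-[(1E,4R)-4,8-dimethylnona-1,7-dien-1-yl]-4-methyl-3-(triethylsilyloxy)hexan-1-ol | CC[C@H](C)[C@@H](O[Si](CC)(CC)CC)[C@@H](/C=C/C[C@H](C)CCC=C(C)C)CO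
F9 | step 21 | (2R,3R,4S)-2-[(1E,4R)-4,8-dimethylnona-1,7-dien-1-yl]-4-methyl-3-(triethylsilyloxy)hexanal | CC[C@H](C)[C@@H](O[Si](CC)(CC)CC)[C@@H](/C=C/C[C@H](C)CCC=C(C)C)C=O
F10 | step 21 | (2R,3R,4S)-2-[(1E,4R)-4,8-dimethylnona-1,7-dien-1-yl]-4-methyl-3-(triethylsilyloxy)hexanoic acid | CC[C@H](C)[C@@H](O[Si](CC)(CC)CC)[C@@H](/C=C/C[C@H](C)CCC=C(C)C)C(=O)O
F11 | step 21 | tert-butyl (2R,3R,4S)-2-[(1E,4R)-4,8-dimethylnona-1,7-dien-1-yl]-4-methyl-3-(triethylsilyloxy)hexanoate | CC[C@H](C)[C@@H](O[Si](CC)(CC)CC)[C@@H](/C=C/C[C@H](C)CCC=C(C)C)C(=O)OC(C)(C)C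
F12 | step 21 | tert-butyl (2R,3R,4S)-2-[(1E,4R)-6-(3,3-dimethyloxiran-2-yl)-4-methylhex-1-en-1-yl]-4-methyl-3-(triethylsilyloxy)hexanoate | CC[C@H](C)[C@@H](O[Si](CC)(CC)CC)[C@@H](/C=C/C[C@H](C)CCC1OC1(C)C)C(=O)OC(C)(C)C
F13 | step 21 | tert-butyl (2R,3R,4S)-4-methyl-2-[(1E,4R)-4-methyl-7-oxohept-1-en-1-yl]-3-(triethylsilyloxy)hexanoate | CC[C@H](C)[C@@H](O[Si](CC)(CC)CC)[C@@H](/C=C/C[C@H](C)CCC=O)C(=O)OC(C)(C)C
F14 | step 22 | tert-butyl (5R)-3-oxo-5-(triethylsilyloxy)hexanoate | C[C@@H](O[Si](CC)(CC)CC)CC(=O)CC(=O)OC(C)(C)C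
F15 | step 22 | tert-butyl (2R,3R,4S)-2-[(1E,4R)-7-chloro-4-methyl-7-oxohept-1-en-1-yl]-4-methyl-3-(triethylsilyloxy)hexanoate | CC[C@H](C)[C@@H](O[Si](CC)(CC)CC)[C@@H](/C=C/C[C@H](C)CCC(Cl)=O)C(=O)OC(C)(C)C
F16 | step 22 | tert-butyl (2R,3R,4S)-2-[(1E,4R,11R)-8-(tert-butoxycarbonyl)-4-methyl-7,9-dioxo-11-(triethylsilyloxy)dodec-1-en-1-yl]-4-methyl-3-(triethylsilyloxy)hexanoate | CC[C@H](C)[C@@H](O[Si](CC)(CC)CC)[C@@H](/C=C/C[C@H](C)CCC(=O)C(C(=O)OC(C)(C)C)C(=O)C[C@@H](C)O[Si](CC)(CC)CC)C(=O)OC(C)(C)C
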